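The readings come from a simulation for substances that don't exist.

I began from a one-step world, in which starting material meets partner and becomes product. The amber run does not fit that world: its product lay flat near 51.1% with 6.8% of starting material still present at 8.00 min.

| flask | starting material | partner | protic impurity | free catalyst | temperature | remark | time |
|---|---|---|---|---|---|---|---|
| amber | 0.050 M | 1 equiv | 0.025 M | 0.05 mol% | 40 °C | the very flask that is asked about, followed so far |  |
| violet | 0.075 M | 1 equiv | 0.025 M | 0.05 mol% | 40 °C | run made earlier |  |
| flask | 0.050 M | 1.00 equiv | 0.0250 M | 0.05 mol% | 40 °C |  | 10 min |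

| run | time / min | product / % | starting material / % |
|---|---|---|---|
| amber | 0.500 | 18.9 | 63.4 |
| amber | 1.50 | 38.7 | 30.1 |
| amber | 3.00 | 49.1 | 14.2 |
| amber | 4.00 | 50.7 | 11.3 |
| amber | 6.00 | 50.8 | 8.8 |
| amber | 8.00 | 51.1 | 6.8 |
| violet | 0.833 | 34.3 | 44.6 |
| violet | 1.50 | 47.1 | 26.9 |
| violet | 2.50 | 56.5 | 16.5 |
| violet | 3.00 | 58.0 | 14.6 |
| violet | 4.00 | 59.0 | 11.6 |
| violet | 5.00 | 58.0 | 11.4 |

(readings scatter by 0.5 percentage points)

- removed product is counted in
- the analysis behind the earlier runs scatters by 0.5 percentage points, standard deviation
- the earlier runs do not show what temperature does; that part of a forecast is a guess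
- additions bring no volume worth counting

- Friday's: at 10 min add partner, 50.0% of the amount charged, then wait 5.0 min
- Tuesday's: at 10 min add free catalyst, 50.0% of the amount charged, then wait 5.0 min
- Wednesday's: at 10 min take out 90% of the product then present, then wait 5.0 min
- Saturday's: change nothing and wait 5.0 min more
- Sunday's: at 10 min raise the temperature by 25 K, then wait 5.0 min

1. product, in percent of the starting material first charged, at 10 min
2. which option adds most product ("none" when 2 percentage points or less is all one gets) (Friday's / Tuesday's / Wednesday's / Saturday's / Sunday's / none)
3. product present, with what was taken out counted in, in percent of the starting material first charged, after Saturday's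
4. product present, with what was taken out counted in, in percent of the starting material first charged, after Sunday's

So I turned the question round and asked what must be true for fresh catalyst to pay. The catalyst in the flask must have died at the stall. If it died after a fixed number of turnovers, the amber and violet runs, both at 0.05 mol%, should stop at one percentage. But violet reads 58.0%, a gap of 6.9 percentage points against a scatter of 0.5 points.

Suppose instead that partner, the limiting reagent, has a first-order loss of its own beside its catalytic use. If free catalyst stood steady, both losses would follow partner and their split would not depend on the partner charge; I took that as a rough estimate only, since the split moves with free catalyst. At 1 equiv the amber plateau reads φ = 51.1%, the partner yield, the part of the charged partner that ends as product. Violet has 1.50 times amber's catalyst concentration, and its higher reading suits that race.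

By my reckoning, Friday's addition carries 26 points of potential product, so starting material sets its ceiling. Continuing amber's decline gives about 5.25% at 10 min. For "none" to win, that figure must fall to 2 points, and it stands above. I therefore chose Friday's and expected the plateau otherwise.

The forecast gave 51% now, 51.1% after Saturday's and 51.4% after Sunday's, and it chose Tuesday's, holding that “The likely cause is dead catalyst”. We part on the option.

The flask gave 51.3%, and Friday's added 5.4 points, while Tuesday's added 0 points.

    catalyst intermediate B → free catalyst + product (k = 41.0 s⁻¹, Ea = 53.0 kJ mol⁻¹)
    partner + free catalyst → catalyst intermediate A (k = 740 M⁻¹ s⁻¹, Ea = 42.0 kJ mol⁻¹)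
    2 free catalyst ⇌ resting dimer (K = 17000 M⁻¹, k = 300 M⁻¹ s⁻¹, Ea = 46.0 kJ mol⁻¹, ΔH = −25.0 kJ mol⁻¹)
    starting material + catalyst intermediate A ⇌ catalyst intermediate B (K = 65.0 M⁻¹, k = 2700 M⁻¹ s⁻¹, Ea = 45.0 kJ mol⁻¹, ΔH = −45.0 kJ mol⁻¹)
    partner → decomposed reagent (k = 0.00840 s⁻¹, Ea = 86.0 kJ mol⁻¹)
    starting material + protic impurity → quenched substrate (k = 0.380 M⁻¹ s⁻¹, Ea = 47.0 kJ mol⁻¹)
    (constants at 40 °C)

At 10.0 min the flask held 0% of its partner, 5.67% of its starting material and 64.6% of its catalyst as free catalyst. Friday's gain stayed below that starting material, far under the 26 points that φ offered. In the neighbour flask with 0.250 equiv of partner, φ gives 12.8%; that flask gave 15.0%, with 0% of its partner and 35% of its starting material left, so its partner yield was 60.0%, above φ.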